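**Plan**

1. Numbering (germacrane): ring carbons C1–C10; furanone ring = O, C3, C2, C1, C10; C4=C5 with C15 on C4; lactone O–C6, C7, C11(=C13), C12; angelate on O–C8; C14 on C10.
2. Cuts, last to first: O–C3 (the 3(2H)-furanone is the cycloisomer of the α'-hydroxy ynone C10(OH)–C1(=O)–C2≡C3); then C1–C2, the alkynyl–carbonyl bond of the ten-membered ring C1–C10 (iodoalkyne at C2, aldehyde at C1); then O8–acyl, C11=C13, C3–C4, C4=C5, C7–C8 and C8–C9.
3. What makes the C1–C2 closure possible: the rigid C1–C2≡C3–C4 rod, the (Z)-C4=C5 turn, the trans-fused lactone across C6–C7 and the quaternary C10 bring C1 and C2 together; C1 sits next to the C10 hydroxyl that afterwards closes the furanone.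
4. Forward order: dithiane/epoxide union (C8–C9); conjugate addition to a butenolide (C7–C8, lactone ring first); growth of C5 into the (Z)-enyne; unmasking and reduction of C8; methylenation and angeloylation; then the ten-membered ring (C1–C2) and last the furanone ring (O–C3).
5. Stereochemistry: C6 from (S)-5-(hydroxymethyl)furan-2(5H)-one and C10 from (S)-2-methylglycidol (both bought); C7 relayed from C6 (trans conjugate addition); C8 relayed from C7/C6 (Felkin–Anh reduction); (Z)-C4=C5 from a (Z)-selective iodo-olefination; angelate geometry bought with angelic acid.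

Key step: step 16

Remark: the free tertiary hydroxyl next to the aldehyde in 23 is assumed to be tolerated by the weakly basic alkynylchromium intermediate, as organochromium additions generally tolerate hydroxyl groups.

**Route**

Step 1
Reactants: 1 (S)-5-(hydroxymethyl)furan-2(5H)-one
Product: 2 (S)-5-{[(tert-butyldiphenylsilyl)oxy]methyl}furan-2(5H)-one
Conditions: TBDPSCl, imidazole, CH2Cl2, 0 °C to rt
Reagents that add atoms: tert-butyl(chloro)diphenylsilane (TBDPSCl), CC(C)(C)[Si](Cl)(c1ccccc1)c1ccccc1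
Why: Silyl ether formation on the primary alcohol under mild imidazole conditions leaves the base-sensitive butenolide and its stereocenter (future C6) untouched and supplies the bulky group that later shields one face of the butenolide.

Step 2
Reactants: 3 1,3-dithiane; 4 (S)-2-methylglycidol
Product: 5 (R)-3-(1,3-dithian-2-yl)-2-methylpropane-1,2-diol
Conditions: n-BuLi, THF, −30 °C; then 4 (0.45 equiv), −30 to 0 °C; aq. NH4Cl
Reagents that add atoms: none
Why: Corey–Seebach umpolung: 2-lithio-1,3-dithiane opens the 2,2-disubstituted epoxide by SN2 attack at its unsubstituted CH2 (C9), so the quaternary carbinol (future C10) is carried over from 4 with no bond to it broken, the first equivalent of base being spent on the hydroxyl.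

Step 3
Reactants: 5 (R)-3-(1,3-dithian-2-yl)-2-methylpropane-1,2-diol
Product: 6 2-{[(4R)-2,2,4-trimethyl-1,3-dioxolan-4-yl]methyl}-1,3-dithiane
Conditions: 2,2-dimethoxypropane, CSA (cat.), acetone, rt
Reagents that add atoms: 2,2-dimethoxypropane, COC(C)(C)OC
Why: Acid-catalysed transacetalization ties the primary (C1) and tertiary (C10) hydroxyls into one dioxolane that should survive the organolithium, fluoride, ylide, palladium and amide-base steps ahead.

Step 4
Reactants: 6 2-{[(4R)-2,2,4-trimethyl-1,3-dioxolan-4-yl]methyl}-1,3-dithiane; 2 (S)-5-{[(tert-butyldiphenylsilyl)oxy]methyl}furan-2(5H)-one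
Product: 7 (4S,5S)-5-{[(tert-butyldiphenylsilyl)oxy]methyl}-4-(2-{[(4R)-2,2,4-trimethyl-1,3-dioxolan-4-yl]methyl}-1,3-dithian-2-yl)dihydrofuran-2(3H)-one (4,5-trans)
Conditions: t-BuLi, THF/HMPA, −78 °C; then 2, −78 °C; aq. NH4Cl
Reagents that add atoms: none
Why: Michael (1,4) addition of the lithiated dithiane, favoured over 1,2-addition by HMPA, should occur on the butenolide face opposite the silyloxymethyl group, so C7 is set trans to C6 by substrate control while C8 arrives as a masked ketone.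

Step 5
Reactants: 7 (the trans lactone of step 4)
Product: 8 (4S,5S)-5-(hydroxymethyl)-4-(2-{[(4R)-2,2,4-trimethyl-1,3-dioxolan-4-yl]methyl}-1,3-dithian-2-yl)dihydrofuran-2(3H)-one
Conditions: TBAF, AcOH, THF, 0 °C to rt
Reagents that add atoms: none
Why: Fluoride-mediated desilylation, buffered with acetic acid to protect the lactone, frees the primary alcohol (C5) while dithiane and acetonide are inert.

Step 6
Reactants: 8 (the primary alcohol of step 5)
Product: 9 (2S,3S)-5-oxo-3-(2-{[(4R)-2,2,4-trimethyl-1,3-dioxolan-4-yl]methyl}-1,3-dithian-2-yl)tetrahydrofuran-2-carbaldehyde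
Conditions: SO3·pyridine, DMSO, i-Pr2NEt, CH2Cl2, 0 °C
Reagents that add atoms: none
Why: Parikh–Doering oxidation gives the aldehyde without oxidizing the dithiane sulfur atoms and is mild enough to keep the α-oxygenated C6 center intact.

Step 7
Reactants: 9 (the aldehyde of step 6)
Product: 10 (4S,5S)-5-[(Z)-2-iodoprop-1-en-1-yl]-4-(2-{[(4R)-2,2,4-trimethyl-1,3-dioxolan-4-yl]methyl}-1,3-dithian-2-yl)dihydrofuran-2(3H)-one
Conditions: [Ph3PEt]I, n-BuLi, THF, rt; iodine, −78 °C; NaN(SiMe3)2, −20 °C; then 9, −78 °C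
Reagents that add atoms: ethyltriphenylphosphonium iodide, CC[P+](c1ccccc1)(c1ccccc1)c1ccccc1.[I-]; iodine, [I][I]
Why: Stork–Zhao-type Wittig olefination with the α-iodo ylide is kinetically controlled at low temperature and should give the (Z)-iodoalkene (iodine cis to C6), which fixes the C4=C5 geometry and brings in C4 and C15.

Step 8
Reactants: 10 (the (Z)-vinyl iodide of step 7); 11 ethynyltrimethylsilane
Product: 12 (4S,5R)-5-[(Z)-2-methyl-4-(trimethylsilyl)but-1-en-3-yn-1-yl]-4-(2-{[(4R)-2,2,4-trimethyl-1,3-dioxolan-4-yl]methyl}-1,3-dithian-2-yl)dihydrofuran-2(3H)-one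
Conditions: PdCl2(PPh3)2 (cat.), CuI (cat.), Et3N, THF, rt
Reagents that add atoms: none
Why: Sonogashira coupling proceeds with retention of alkene geometry, placing the alkyne (C3, C2) cis to C6, and the silyl cap protects the alkyne terminus for the amide-base step.

Step 9
Reactants: 12 (the silyl enyne of step 8)
Product: 13 (4S,5R)-5-[(Z)-2-methyl-4-(trimethylsilyl)but-1-en-3-yn-1-yl]-4-{[(4R)-2,2,4-trimethyl-1,3-dioxolan-4-yl]acetyl}dihydrofuran-2(3H)-one
Conditions: MeI, CaCO3, MeCN/H2O, 45 °C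
Reagents that add atoms: water, O
Why: Alkylative hydrolysis of the dithioacetal (S-methylation, then hydrolysis of the sulfonium) unmasks the C8 ketone under buffered, near-neutral conditions that should spare the acetonide, the silylalkyne and the β-acyloxy ketone.

Step 10
Reactants: 13 (the C8 ketone of step 9)
Product: 14 (4R,5R)-4-{(1R)-1-hydroxy-2-[(4R)-2,2,4-trimethyl-1,3-dioxolan-4-yl]ethyl}-5-[(Z)-2-methyl-4-(trimethylsilyl)but-1-en-3-yn-1-yl]dihydrofuran-2(3H)-one
Conditions: LiBH(s-Bu)3 (L-Selectride), THF, −78 °C; aq. NH4Cl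
Reagents that add atoms: none
Why: Felkin–Anh delivery of the bulky, non-chelating hydride anti to the C7–C6 bond of the α-branched ketone should give the (8R) alcohol (O8 anti to C11 and 1,3-anti to O6, the two inductions reinforcing each other) at a temperature where the lactone is not reduced.

Step 11
Reactants: 14 (the C8 alcohol of step 10)
Product: 17 (4R,5R)-4-{(1R)-1-hydroxy-2-[(4R)-2,2,4-trimethyl-1,3-dioxolan-4-yl]ethyl}-3-methylidene-5-[(Z)-2-methyl-4-(trimethylsilyl)but-1-en-3-yn-1-yl]dihydrofuran-2(3H)-one, via Mannich base 15 (not isolated), via ammonium iodide 16 (not isolated)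
Conditions: LiN(i-Pr)2 (LDA, 2.5 equiv), THF, −78 °C; Eschenmoser's salt, −78 to 0 °C; then MeI, MeOH, rt; then aq. NaHCO3, CH2Cl2, rt
Reagents that add atoms: Eschenmoser's salt (N,N-dimethylmethyleneiminium iodide), C=[N+](C)C.[I-]
Why: Eschenmoser α-methylenation: the lactone enolate (formed beside the C8 alkoxide with excess base) is aminomethylated at C11, and quaternization followed by E1cB elimination installs C11=C13, erasing the transient C11 stereocenter.

Step 12
Reactants: 17 (the α-methylene lactone alcohol of step 11); 18 angelic acid, (Z)-2-methylbut-2-enoic acid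
Product: 20 (1R)-1-[(2R,3R)-4-methylidene-2-[(Z)-2-methyl-4-(trimethylsilyl)but-1-en-3-yn-1-yl]-5-oxotetrahydrofuran-3-yl]-2-[(4R)-2,2,4-trimethyl-1,3-dioxolan-4-yl]ethyl (Z)-2-methylbut-2-enoate, via mixed anhydride 19 (not isolated)
Conditions: 18, 2,4,6-trichlorobenzoyl chloride, Et3N, toluene, rt; then 17, 80 °C
Reagents that add atoms: none
Why: Yamaguchi-type acylation through the mixed anhydride esterifies the hindered C8 hydroxyl without the nucleophilic catalysts that isomerize angelate to tiglate, and C8 keeps its configuration because its C–O bond is not touched.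

Step 13
Reactants: 20 (the angelate of step 12)
Product: 21 (1R)-1-[(2R,3R)-2-[(Z)-4-iodo-2-methylbut-1-en-3-yn-1-yl]-4-methylidene-5-oxotetrahydrofuran-3-yl]-2-[(4R)-2,2,4-trimethyl-1,3-dioxolan-4-yl]ethyl (Z)-2-methylbut-2-enoate
Conditions: NIS, AgNO3 (cat.), acetone, rt, dark
Reagents that add atoms: N-iodosuccinimide, O=C1CCC(=O)N1I
Why: Silver-catalysed iododesilylation converts the alkynylsilane directly into the 1-iodoalkyne, the alkenes being inert to NIS in the absence of a nucleophile.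

Step 14
Reactants: 21 (the iodoalkyne of step 13)
Product: 22 (1R,3R)-3,4-dihydroxy-1-[(2R,3R)-2-[(Z)-4-iodo-2-methylbut-1-en-3-yn-1-yl]-4-methylidene-5-oxotetrahydrofuran-3-yl]-3-methylbutyl (Z)-2-methylbut-2-enoate
Conditions: AcOH/H2O (4:1), 40 °C
Reagents that add atoms: none
Why: Mild aqueous acid hydrolyses the dioxolane, while the angelate, the iodoalkyne and the α-methylene lactone are stable to acid.

Step 15
Reactants: 22 (the diol of step 14)
Product: 23 (1R,3R)-3-hydroxy-1-[(2R,3R)-2-[(Z)-4-iodo-2-methylbut-1-en-3-yn-1-yl]-4-methylidene-5-oxotetrahydrofuran-3-yl]-3-methyl-4-oxobutyl (Z)-2-methylbut-2-enoate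
Conditions: SO3·pyridine, DMSO, i-Pr2NEt, CH2Cl2, 0 °C
Reagents that add atoms: none
Why: Parikh–Doering oxidation can only touch the primary alcohol (the tertiary one has no carbinol hydrogen) and gives the non-enolizable α-hydroxy aldehyde C1, to be used without storage.

Step 16
Reactants: 23 (the seco iodoalkyne aldehyde of step 15)
Product: 24 ten-membered cyclic enyne diol: (6R,7R,8R,10R)-1,10-dihydroxy-8-angeloyloxy-germacra-4(Z),11(13)-dien-2-yn-6,12-olide, either epimer at C1
Conditions: CrCl2 (excess), NiCl2 (cat.), THF, rt, slow addition of 23, high dilution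
Reagents that add atoms: none
Why: Nozaki–Hiyama–Kishi reaction: zerovalent nickel formed in situ inserts into the C(sp)–I bond and transmetalates to chromium (CrCl2 also reduces the iodoalkyne directly), and the resulting alkynyl species of trivalent chromium adds to the C1 aldehyde to form the C1–C2 bond. The closest known reaction type is the chromium-mediated cyclization of iodoalkyne aldehydes to medium-ring cyclic enynes and enediynes. The ten-membered carbocycle C1–C10 closes by exo attack on the aldehyde carbonyl with the alkyne inside the new ring, the C1–C2≡C3–C4 rod, the (Z)-C4=C5 turn, the trans-fused lactone at C6–C7 and the quaternary C10 holding the termini within reach. The new carbinol center at C1 is not controlled and need not be, because it is oxidized in the next step. The step needs chemoselectivity for the aldehyde over the lactone, the angelate and the α-methylene lactone, and ring closure over oligomerization; the first follows from the low basicity and carbonyl selectivity of organochromium reagents, the second from high dilution with slow addition and the preorganized seco chain.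

Step 17
Reactants: 24 (the cyclic propargylic diol of step 16)
Product: 26 15-deoxybudlein A, via cyclic ynone 25 (not isolated)
Conditions: MnO2, CH2Cl2, rt; filtration; AuCl3 (cat.), CH2Cl2, rt
Reagents that add atoms: none
Why: MnO2 oxidizes only the propargylic alcohol to the α'-hydroxy ynone, and gold-catalysed 5-endo-dig addition of the C10 hydroxyl to C3 (alkyne π-activation, then protodeauration) cycloisomerizes it to the 3(2H)-furanone without touching any stereocenter.

**Compound list**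

1 | (S)-5-(hydroxymethyl)furan-2(5H)-one | OC[C@H]1OC(=O)C=C1 | starting material
2 | (S)-5-{[(tert-butyldiphenylsilyl)oxy]methyl}furan-2(5H)-one | CC(C)(C)[Si](OC[C@H]1OC(=O)C=C1)(c1ccccc1)c1ccccc1 | intermediate
3 | 1,3-dithiane | C1CSCSC1 | starting material
4 | (S)-2-methylglycidol, (S)-(2-methyloxiran-2-yl)methanol | OC[C@@]1(C)CO1 | starting material
5 | (R)-3-(1,3-dithian-2-yl)-2-methylpropane-1,2-diol | OC[C@@](C)(CC1SCCCS1)O | intermediate
6 | 2-{[(4R)-2,2,4-trimethyl-1,3-dioxolan-4-yl]methyl}-1,3-dithiane | CC1(C)OC[C@@](C)(CC2SCCCS2)O1 | intermediate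
7 | (4S,5S)-5-{[(tert-butyldiphenylsilyl)oxy]methyl}-4-(2-{[(4R)-2,2,4-trimethyl-1,3-dioxolan-4-yl]methyl}-1,3-dithian-2-yl)dihydrofuran-2(3H)-one | O=C1C[C@@H]([C@@H](CO[Si](c2ccccc2)(c2ccccc2)C(C)(C)C)O1)C2(C[C@]3(C)COC(C)(C)O3)SCCCS2 | intermediate
8 | (4S,5S)-5-(hydroxymethyl)-4-(2-{[(4R)-2,2,4-trimethyl-1,3-dioxolan-4-yl]methyl}-1,3-dithian-2-yl)dihydrofuran-2(3H)-one | O=C1C[C@@H]([C@@H](CO)O1)C2(C[C@]3(C)COC(C)(C)O3)SCCCS2 | intermediate
9 | (2S,3S)-5-oxo-3-(2-{[(4R)-2,2,4-trimethyl-1,3-dioxolan-4-yl]methyl}-1,3-dithian-2-yl)tetrahydrofuran-2-carbaldehyde | O=C1C[C@@H]([C@@H](C=O)O1)C2(C[C@]3(C)COC(C)(C)O3)SCCCS2 | intermediate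
10 | (4S,5S)-5-[(Z)-2-iodoprop-1-en-1-yl]-4-(2-{[(4R)-2,2,4-trimethyl-1,3-dioxolan-4-yl]methyl}-1,3-dithian-2-yl)dihydrofuran-2(3H)-one | O=C1C[C@@H]([C@@H](/C=C(/C)I)O1)C2(C[C@]3(C)COC(C)(C)O3)SCCCS2 | intermediate
11 | ethynyltrimethylsilane | C#C[Si](C)(C)C | starting material
12 | (4S,5R)-5-[(Z)-2-methyl-4-(trimethylsilyl)but-1-en-3-yn-1-yl]-4-(2-{[(4R)-2,2,4-trimethyl-1,3-dioxolan-4-yl]methyl}-1,3-dithian-2-yl)dihydrofuran-2(3H)-one | O=C1C[C@@H]([C@@H](/C=C(/C)C#C[Si](C)(C)C)O1)C2(C[C@]3(C)COC(C)(C)O3)SCCCS2 | intermediate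
13 | (4S,5R)-5-[(Z)-2-methyl-4-(trimethylsilyl)but-1-en-3-yn-1-yl]-4-{[(4R)-2,2,4-trimethyl-1,3-dioxolan-4-yl]acetyl}dihydrofuran-2(3H)-one | O=C1C[C@@H]([C@@H](/C=C(/C)C#C[Si](C)(C)C)O1)C(=O)C[C@]2(C)COC(C)(C)O2 | intermediate
14 | (4R,5R)-4-{(1R)-1-hydroxy-2-[(4R)-2,2,4-trimethyl-1,3-dioxolan-4-yl]ethyl}-5-[(Z)-2-methyl-4-(trimethylsilyl)but-1-en-3-yn-1-yl]dihydrofuran-2(3H)-one | O=C1C[C@@H]([C@@H](/C=C(/C)C#C[Si](C)(C)C)O1)[C@H](O)C[C@]2(C)COC(C)(C)O2 | intermediate
15 | Mannich base: 3-[(dimethylamino)methyl] derivative of 14 (configuration at the lactone α-carbon not defined) | O=C1C(CN(C)C)[C@@H]([C@@H](/C=C(/C)C#C[Si](C)(C)C)O1)[C@H](O)C[C@]2(C)COC(C)(C)O2 | intermediate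
16 | ammonium iodide: N-methyl quaternary salt of 15 | O=C1C(C[N+](C)(C)C)[C@@H]([C@@H](/C=C(/C)C#C[Si](C)(C)C)O1)[C@H](O)C[C@]2(C)COC(C)(C)O2.[I-] | intermediate
17 | (4R,5R)-4-{(1R)-1-hydroxy-2-[(4R)-2,2,4-trimethyl-1,3-dioxolan-4-yl]ethyl}-3-methylidene-5-[(Z)-2-methyl-4-(trimethylsilyl)but-1-en-3-yn-1-yl]dihydrofuran-2(3H)-one | O=C1C(=C)[C@@H]([C@@H](/C=C(/C)C#C[Si](C)(C)C)O1)[C@H](O)C[C@]2(C)COC(C)(C)O2 | intermediate
18 | angelic acid, (Z)-2-methylbut-2-enoic acid | C/C=C(/C)C(=O)O | starting material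
19 | mixed anhydride of angelic acid and 2,4,6-trichlorobenzoic acid | C/C=C(/C)C(=O)OC(=O)c1c(Cl)cc(Cl)cc1Cl | intermediate
20 | (1R)-1-[(2R,3R)-4-methylidene-2-[(Z)-2-methyl-4-(trimethylsilyl)but-1-en-3-yn-1-yl]-5-oxotetrahydrofuran-3-yl]-2-[(4R)-2,2,4-trimethyl-1,3-dioxolan-4-yl]ethyl (Z)-2-methylbut-2-enoate | O=C1C(=C)[C@@H]([C@@H](/C=C(/C)C#C[Si](C)(C)C)O1)[C@H](OC(=O)/C(C)=C\C)C[C@]2(C)COC(C)(C)O2 | intermediate
21 | (1R)-1-[(2R,3R)-2-[(Z)-4-iodo-2-methylbut-1-en-3-yn-1-yl]-4-methylidene-5-oxotetrahydrofuran-3-yl]-2-[(4R)-2,2,4-trimethyl-1,3-dioxolan-4-yl]ethyl (Z)-2-methylbut-2-enoate | O=C1C(=C)[C@@H]([C@@H](/C=C(/C)C#CI)O1)[C@H](OC(=O)/C(C)=C\C)C[C@]2(C)COC(C)(C)O2 | intermediate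
22 | (1R,3R)-3,4-dihydroxy-1-[(2R,3R)-2-[(Z)-4-iodo-2-methylbut-1-en-3-yn-1-yl]-4-methylidene-5-oxotetrahydrofuran-3-yl]-3-methylbutyl (Z)-2-methylbut-2-enoate | O=C1C(=C)[C@@H]([C@@H](/C=C(/C)C#CI)O1)[C@H](OC(=O)/C(C)=C\C)C[C@@](C)(O)CO | intermediate
23 | (1R,3R)-3-hydroxy-1-[(2R,3R)-2-[(Z)-4-iodo-2-methylbut-1-en-3-yn-1-yl]-4-methylidene-5-oxotetrahydrofuran-3-yl]-3-methyl-4-oxobutyl (Z)-2-methylbut-2-enoate | O=C1C(=C)[C@@H]([C@@H](/C=C(/C)C#CI)O1)[C@H](OC(=O)/C(C)=C\C)C[C@@](C)(O)C=O | intermediate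
24 | ten-membered cyclic enyne diol: (6R,7R,8R,10R)-1,10-dihydroxy-8-angeloyloxy-germacra-4(Z),11(13)-dien-2-yn-6,12-olide, either epimer at C1 | C=C1C(=O)O[C@@H]2/C=C(/C)C#CC(O)[C@](C)(O)C[C@@H](OC(=O)/C(C)=C\C)[C@@H]12 | intermediate
25 | cyclic α'-hydroxy ynone: the 1-oxo analogue of 24 | C=C1C(=O)O[C@@H]2/C=C(/C)C#CC(=O)[C@](C)(O)C[C@@H](OC(=O)/C(C)=C\C)[C@@H]12 | intermediate
26 | 15-deoxybudlein A | C=C1C(=O)O[C@@H]2/C=C(/C)C3=CC(=O)[C@@](C)(C[C@@H](OC(=O)/C(C)=C\C)[C@@H]12)O3 | target

**Totals and risks**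

Total step count: 17. Longest linear sequence: 16 steps (steps 2 to 17, from 3 and 4 to 26); the other branch (step 1, then steps 4 to 17) has 15.

Steps most likely to fail:

1. Step 16 (macrocyclization). Intermolecular coupling or protonation of the alkynylchromium species may outrun ring closure. The fallback forms the same C1–C2 bond by a unimolecular dipolar cycloaddition of a hindered, slowly dimerizing nitrile oxide; it sets out from 14 and returns at 26. Desilylation of the alkyne of 14 (TBAF, AcOH) would give the terminal enyne alcohol F1, and silylation (TBSOTf, 2,6-lutidine) its TBS ether F2. Acetonide hydrolysis (aq. AcOH) would give the diol F3, Parikh–Doering oxidation the hydroxy aldehyde F4, and NH2OH·HCl/NaOAc the aldoxime F5. Chlorination with NCS to the hydroximoyl chloride F6 and slow addition to Et3N at high dilution would generate the nitrile oxide F7, which should add across the terminal alkyne (C1 to C2, O to C3) to give the bridged isoxazole F8, a masked 1,3-dicarbonyl. Eschenmoser methylenation as in step 11, through the Mannich base F9 and the ammonium iodide F10, would give the α-methylene lactone F11. HF·pyridine would then free the C8 alcohol F12, and acylation with 19 would give the angelate F13. Reductive N–O cleavage with Mo(CO)6 in wet MeCN would give the enaminone F14, and aqueous acetic acid should hydrolyse it and close the furanone by attack of the C10 hydroxyl on C3, giving 26.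

2. Step 7 (iodo-olefination). Poor Z/E control and base-induced epimerization of the α-oxygenated aldehyde are possible. The fallback builds the trisubstituted alkene by two stereospecific cross-couplings; it sets out from 9 and returns at 12. Corey–Fuchs-type dibromo-olefination (CBr4, PPh3, Et3N) would give the 1,1-dibromoalkene F15. Palladium-catalysed trans-selective monomethylation (Me2Zn, PdCl2(DPEphos)) should replace the bromine trans to C6 and give the (Z)-vinyl bromide F16. Sonogashira coupling of F16 with 11 (PdCl2(PPh3)2, CuI, Et3N) would give 12 with retention.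

3. Step 10 (ketone reduction). Facial selectivity may be poor, and the lactone carboxylate may be lost by β-elimination from the β-acyloxy ketone. The fallback replaces substrate control by catalyst control; it sets out from 13 and returns at 14. Corey–Bakshi–Shibata reduction with (S)-2-methyl-CBS-oxazaborolidine and catecholborane (toluene, −78 °C) should deliver hydride to the face that gives the (8R) alcohol, taking the ring-branched C7 side as the large group, under neutral conditions; no new compound arises (F0).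

**Further compounds**

F1 | step 16 | terminal enyne alcohol (14 without the alkynyl silyl group) | O=C1C[C@@H]([C@@H](/C=C(/C)C#C)O1)[C@H](O)C[C@]2(C)COC(C)(C)O2
F2 | step 16 | C8 TBS ether of F1 | O=C1C[C@@H]([C@@H](/C=C(/C)C#C)O1)[C@H](O[Si](C)(C)C(C)(C)C)C[C@]2(C)COC(C)(C)O2
F3 | step 16 | primary/tertiary diol from F2 | O=C1C[C@@H]([C@@H](/C=C(/C)C#C)O1)[C@H](O[Si](C)(C)C(C)(C)C)C[C@@](C)(O)CO
F4 | step 16 | α-hydroxy aldehyde from F3 | O=C1C[C@@H]([C@@H](/C=C(/C)C#C)O1)[C@H](O[Si](C)(C)C(C)(C)C)C[C@@](C)(O)C=O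
F5 | step 16 | aldoxime of F4 | O=C1C[C@@H]([C@@H](/C=C(/C)C#C)O1)[C@H](O[Si](C)(C)C(C)(C)C)C[C@@](C)(O)/C=N/O
F6 | step 16 | hydroximoyl chloride from F5 | O=C1C[C@@H]([C@@H](/C=C(/C)C#C)O1)[C@H](O[Si](C)(C)C(C)(C)C)C[C@@](C)(O)C(Cl)=NO
F7 | step 16 | nitrile oxide from F6 | O=C1C[C@@H]([C@@H](/C=C(/C)C#C)O1)[C@H](O[Si](C)(C)C(C)(C)C)C[C@@](C)(O)C#[N+][O-]
F8 | step 16 | bridged isoxazole macrocycle (N on C1, O on C3), saturated lactone, C8 TBS ether | C1C(=O)O[C@@H]2/C=C(/C)c3cc(no3)[C@](C)(O)C[C@@H](O[Si](C)(C)C(C)(C)C)[C@@H]12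
F9 | step 16 | Mannich base of F8 at C11 | CN(C)CC1C(=O)O[C@@H]2/C=C(/C)c3cc(no3)[C@](C)(O)C[C@@H](O[Si](C)(C)C(C)(C)C)[C@@H]12
F10 | step 16 | ammonium iodide from F9 | C[N+](C)(C)CC1C(=O)O[C@@H]2/C=C(/C)c3cc(no3)[C@](C)(O)C[C@@H](O[Si](C)(C)C(C)(C)C)[C@@H]12.[I-]
F11 | step 16 | α-methylene lactone isoxazole, C8 TBS ether | C=C1C(=O)O[C@@H]2/C=C(/C)c3cc(no3)[C@](C)(O)C[C@@H](O[Si](C)(C)C(C)(C)C)[C@@H]12
F12 | step 16 | C8 alcohol from F11 | C=C1C(=O)O[C@@H]2/C=C(/C)c3cc(no3)[C@](C)(O)C[C@@H](O)[C@@H]12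
F13 | step 16 | C8 angelate of F12 | C=C1C(=O)O[C@@H]2/C=C(/C)c3cc(no3)[C@](C)(O)C[C@@H](OC(=O)/C(C)=C\C)[C@@H]12
F14 | step 16 | enaminone (1-amino-3-oxo, C1=C2) from F13 | C=C1C(=O)O[C@@H]2/C=C(/C)C(=O)/C=C(\N)[C@](C)(O)C[C@@H](OC(=O)/C(C)=C\C)[C@@H]12
F15 | step 7 | 1,1-dibromoalkene from 9 | O=C1C[C@@H]([C@@H](C=C(Br)Br)O1)C2(C[C@]3(C)COC(C)(C)O3)SCCCS2
F16 | step 7 | (Z)-vinyl bromide (bromo analogue of 10) | O=C1C[C@@H]([C@@H](/C=C(/C)Br)O1)C2(C[C@]3(C)COC(C)(C)O3)SCCCS2
F0 | step 10 | none | none
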